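**Assumption:** the target has no stereocentre and no alkene of open geometry, so all SMILES carry no stereodescriptors; compounds 1, 3 and 7 are taken as purchasable.

## Analysis of the target

The target is a pentacyclic flavone: ring A (benzo ring) and ring C (4-pyranone) form the chromone, ring B is a 4′,5′-catechol on C2, ring E is a 2,2-dimethyl-2H-pyran fused through O7 and C8, and ring D is a seven-membered oxepine C2–C3–CH2–C(=CMe2)–O–C2′–C1′. The feature that decides the strategy sits in ring D: a C5 unit is bound through its central sp2 carbon to O2′ and through its CH2 terminus to C3, with the isopropylidene exocyclic. This is the pattern that a propargylic C3 electrophile delivers to an oxygen and then a carbon nucleophile. The chromene alkene is ring-locked and the other two alkenes end in two methyl groups, so no stereochemistry has to be controlled. The tetrasubstituted aryl enol ether is the most fragile group (acid would hydrolyse it or move the double bond), followed by the catechol (oxidation) and the C6 prenyl group next to the 5-OH (acid-induced chroman formation). Ring A is hexasubstituted, and the two oxygens ortho to its acyl carbon (O1 and O5) differ only in their neighbours (pyran carbon versus prenyl), so the closure of ring C is regiochemically ambiguous unless these oxygens are told apart by construction. Finally, C3 is a nucleophile only before ring C is aromatic, so ring D and ring C must be built in the right order and without acid once the enol ether exists.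

## Retrosynthetic reasoning

**14 back to 11 (C6–prenyl and the free phenols).** The catechol is unmasked last from bis-silyl ether 13 with buffered fluoride. The prenyl group of 13 is traced to the allyl group of 12 (cross-metathesis), and the C6–CH2 bond of 12 is cut back to the O5–allyl bond of 11 (aromatic Claisen). In 11, C6 is the only free ortho position, so the rearrangement has no choice. The allyl group therefore protects O5 while ring C is closed and then becomes the carbon substituent.

**11 back to 9 and 6 (ring C: C3–C4 and O1–C2).** Cutting these two bonds separates the ring-B/ring-D ketone 9 from the ring-A/ring-E acyl donor 6. Compound 6 is a salicylate acetonide: the carboxyl carbon (future C4) and the oxygen next to the pyran carbon (future O1) are tied together in the dioxinone ring, while the other ortho oxygen carries the allyl group. C-acylation of the enolate of 9 releases only the correct phenol (in diketone 10), and ring C closes under base, so the enol ether never meets acid.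

**9 back to 8 and 2 (ring D, key disconnection).** Both bonds that the C5 unit makes to the rest of the molecule are cut at once: the O2′–C bond to the isopropylidene-bearing carbon and the bond between the ring-D CH2 and the ketone α-carbon (future C3). The forward reaction is a (4+3) annulation of hydroxyacetophenone 8 with propargylic carbonate 2 under palladium catalysis. It is placed at the acetophenone stage on purpose: the carbon acid is then a simple methyl ketone, so the phenol must react first. At the stage of a 1,3-diketone such as 10 the soft carbanion would take the central carbon and give the wrong connectivity.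

**6 back to 3 and 2 (ring E and the O5 mask).** The O5–allyl bond is cut to give 5. The pyran of 5 is cut at C8–C4(pyran) and traced to propargyl ether 4 (propargyl Claisen, hydrogen shift, electrocyclisation), and 4 comes from commercial dihydroxy-benzodioxinone 3 and the same carbonate 2. Reagent 2 thus supplies two of the three C5 units: copper catalysis places oxygen on its tertiary carbon, palladium catalysis places oxygen on its central carbon.

**8 back to 7, and 2 back to 1.** Selective silylation of the two non-chelated phenols of 7, and carbonate formation from alcohol 1.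

## Alternatives that were turned down

**Alternative 1:** the textbook route cuts the O2′–C(enol) bond of ring D last. The forward key step is a copper-catalysed intramolecular O-vinylation (Ullmann-type) of the 2′-phenol of vinyl bromide A1, a complete flavone reached by Baker–Venkataraman chemistry and C3 alkylation with a 1,2-dibromo C5 reagent. It was turned down for these reasons:
- The coupling joins a tetrasubstituted vinyl bromide to a hindered phenol in a seven-membered closure, at high temperature with carbonate base, on the most valuable intermediate.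
- A1 needs four phenols differentiated (one free, three masked).
- The ambiguity of the two ortho oxygens of ring A is left unsolved, and the route is several steps longer.

**Alternative 2:** cut the exocyclic C=C bond of ring D. The forward key step is isopropylidenation of the seven-membered aryl lactone A2 (C3–CH2–C(=O)–O–C2′) with a thioacetal-derived titanocene alkylidene (Cp2Ti[P(OEt)3]2). It was turned down for these reasons:
- Tetrasubstituted alkylidene transfer to an ester is the least efficient class of this olefination.
- The aryl ester is an activated acyl group that thiolate or low-valent titanium can open, and the chromone enone competes for the reagent.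
- A2 itself needs an extra C2 homologation at C3, and the risk again comes at the end.

**Alternative 3:** the biomimetic cut removes the O2′–C bond oxidatively, starting from the 3-prenyl-2′-hydroxyflavone A3 in a Wacker-type cyclisation with divalent palladium. It was turned down for these reasons:
- Oxypalladation at the inner alkene carbon places palladium on the tertiary carbon, and β-hydride elimination then goes to a methyl group, giving the isopropenyl ether A4 and not the enol ether.
- The competing allylic C–H activation leads, by attack at the benzylic allyl terminus, to the six-membered pyran A5.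
- The constitution of ring D is therefore not under control, and the oxidant also threatens the catechol and the chromene.

Key step: step 6

## Route

**Step 1**
Reactants: 1 2-methylbut-3-yn-2-ol
Product: 2 methyl 2-methylbut-3-yn-2-yl carbonate
Conditions: n-BuLi (1.0 equiv), THF, −78 °C; ClCO2Me, −78 → 0 °C
Reagents that add atoms: methyl chloroformate, COC(=O)Cl
Why: Acylation of the lithium alkoxide with a chloroformate (carbonate formation); one equivalent of base removes only the O–H, which is far more acidic than the alkyne C–H.

**Step 2**
Reactants: 3 5,7-dihydroxy-2,2-dimethyl-4H-1,3-benzodioxin-4-one; 2 methyl 2-methylbut-3-yn-2-yl carbonate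
Product: 4 5-hydroxy-2,2-dimethyl-7-[(2-methylbut-3-yn-2-yl)oxy]-4H-1,3-benzodioxin-4-one
Conditions: CuCl2·2H2O (1 mol %), DBU (1.2 equiv), MeCN, 0 °C
Reagents that add atoms: none
Why: Copper-catalysed propargylic etherification of a phenol (copper acetylide/allenylidene attacked at the tertiary carbon). The 7-OH is the only phenol not chelated to the lactone carbonyl and the more acidic one, so it should react selectively.

**Step 3**
Reactants: 4 5-hydroxy-2,2-dimethyl-7-[(2-methylbut-3-yn-2-yl)oxy]-4H-1,3-benzodioxin-4-one
Product: 5 5-hydroxy-2,2-dimethyl-4H-1,3-benzodioxin-4-one carrying a 2,2-dimethyl-2H-pyran fused through O at C7 and CH=CH at C8 (angular)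
Conditions: N,N-diethylaniline, 150 °C
Reagents that add atoms: none
Why: Aromatic propargyl Claisen rearrangement, then 1,5-hydrogen shift and oxa-6π-electrocyclisation (thermal 2,2-dimethylchromene synthesis). The [3,3] shift is expected at C8 and not C6 by analogy with 5-hydroxy-7-propargyloxychromones and 1-hydroxy-3-propargyloxyacridones, which cyclise in the angular sense.

**Step 4**
Reactants: 5 angular pyrano-benzodioxinone with free 5-OH
Product: 6 5-(allyloxy) ether of 5
Conditions: allyl bromide (1.5 equiv), K2CO3 (2 equiv), DMF, 50 °C
Reagents that add atoms: allyl bromide, C=CCBr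
Why: Williamson etherification of the chelated phenol. The allyl group masks O5 until ring C is closed and is the source of the C6 side chain.

**Step 5**
Reactants: 7 1-(2,4,5-trihydroxyphenyl)ethanone
Product: 8 1-[2-hydroxy-4,5-bis(triisopropylsilyloxy)phenyl]ethanone
Conditions: iPr3SiCl (2.2 equiv), imidazole (4.5 equiv), DMF, 0 °C → rt
Reagents that add atoms: chlorotriisopropylsilane, CC(C)[Si](Cl)(C(C)C)C(C)C
Why: Silylation of the two non-chelated phenols. The 2-OH is hydrogen-bonded to the acetyl group, far less nucleophilic towards the bulky silyl chloride, and should stay free.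

**Step 6**
Reactants: 8 1-[2-hydroxy-4,5-bis(triisopropylsilyloxy)phenyl]ethanone; 2 methyl 2-methylbut-3-yn-2-yl carbonate
Product: 9 2-(propan-2-ylidene)-7,8-bis(triisopropylsilyloxy)-3,4-dihydro-1-benzoxepin-5(2H)-one
Conditions: 2 (1.2 equiv), Pd2(dba)3·CHCl3 (2.5 mol %), DPEphos (6 mol %), Cs2CO3 (20 mol %), 1,4-dioxane, 80 °C
Reagents that add atoms: none
Why: Proposed new method: zerovalent palladium ionises carbonate 2 (SN2′, loss of CO2) to a cationic η3-propargyl/allenyl complex of divalent palladium and methoxide, which deprotonates the only acidic site of 8, the phenol; the phenoxide attacks the central carbon of the C3 ligand, and protonation of the resulting palladacyclobutene at the former alkyne CH gives a 2-aryloxy-π-allyl palladium complex with CH2 and CMe2 termini. The methyl ketone is then enolised (methoxide, Cs2CO3) and its α-carbon attacks the CH2 terminus intramolecularly, releasing zerovalent palladium. The closest known reaction type is the palladium-catalysed double nucleophilic substitution of propargylic carbonates, which gives furans from β-keto esters, 2-alkylidene-1,4-benzodioxanes from catechols and 2-alkylidenechromans from 2-(2-hydroxyphenyl)acetates (oxygen first, carbon second); a seven-membered ring closed by a simple ketone enolate goes beyond this precedent. The oxepine closes in the allylic alkylation, formally a 7-exo-tet displacement of palladium at the CH2 end of the σ-allyl form, so the isopropylidene ends up exocyclic. No stereocentre is formed and the new alkene has no geometry because both substituents are methyl. Two selectivities are needed: oxygen before carbon, secured because the carbon acid is a non-stabilised ketone about ten pKa units weaker than the phenol (a 1,3-diketone such as 10 would attack the central carbon through carbon instead); and CH2 over CMe2 in the ring closure, secured by the steric demand of the enolate carbon, both modes giving a seven-membered ring. C-Alkylation is irreversible, whereas capture of the allyl complex by a second phenoxide is reversible and should funnel to 9.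

**Step 7**
Reactants: 9 benzoxepinone; 6 5-(allyloxy) pyrano-benzodioxinone
Product: 11 5-O-allyl 6-unsubstituted 4′,5′-bis(triisopropylsilyl) analogue of the target (rings A to E complete), via 1,3-diketone 10 (not isolated)
Conditions: LiN(SiMe3)2 (2.2 equiv), THF, −78 °C; 6, −78 → 0 °C; AcOH (2.2 equiv); then DBU (30 mol %), 4 Å MS, toluene, 80 °C
Reagents that add atoms: none
Why: Claisen-type C-acylation of the lithium enolate of 9 (only one enolisable position) by salicylate acetonide 6, which loses acetone and frees only the phenol next to the pyran carbon, so only this oxygen can close ring C. Base-mediated cyclodehydration (hemiketal formation, E1cB loss of hydroxide, as in one-pot Baker–Venkataraman flavone syntheses) forms the 4-pyranone without acid; the stereocentre of racemic 10 is destroyed.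

**Step 8**
Reactants: 11 5-O-allyl tetracyclic chromone
Product: 12 6-allyl-5-hydroxy analogue (4′,5′-bis(triisopropylsilyl) ether)
Conditions: N,N-diethylaniline, 190 °C, argon
Reagents that add atoms: none
Why: Aromatic Claisen rearrangement ([3,3]) of the aryl allyl ether. C6 is the only free ortho position (C4a is a ring fusion, the para position C8 is substituted), and tautomerisation regenerates the chelated 5-OH.

**Step 9**
Reactants: 12 6-allyl-5-hydroxy compound
Product: 13 4′,5′-bis(triisopropylsilyl) ether of the target
Conditions: 2-methylbut-2-ene (excess)/CH2Cl2, second-generation Grubbs catalyst RuCl2(H2IMes)(PCy3)(=CHPh) (5 mol %), 40 °C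
Reagents that add atoms: 2-methylbut-2-ene, CC=C(C)C
Why: Olefin cross-metathesis of the terminal allyl alkene with excess trisubstituted alkene gives the prenyl group. The ring-locked chromene alkene and the tetrasubstituted enol ether are too hindered to engage the ruthenium carbene.

**Step 10**
Reactants: 13 bis(triisopropylsilyl) ether of the target
Product: 14 isocycloheterophyllin
Conditions: Bu4NF (2.5 equiv), AcOH (2.5 equiv), THF, 0 °C, argon
Reagents that add atoms: none
Why: Fluoride cleavage of the two aryl silyl ethers, buffered with acetic acid so that the enol ether meets no strong acid and the catechol no strong base.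

## Compound list

1 | 2-methylbut-3-yn-2-ol | CC(C)(O)C#C | starting material
2 | methyl 2-methylbut-3-yn-2-yl carbonate | COC(=O)OC(C)(C)C#C | intermediate
3 | 5,7-dihydroxy-2,2-dimethyl-4H-1,3-benzodioxin-4-one | CC1(C)OC(=O)c2c(O)cc(O)cc2O1 | starting material
4 | 5-hydroxy-2,2-dimethyl-7-[(2-methylbut-3-yn-2-yl)oxy]-4H-1,3-benzodioxin-4-one | CC1(C)OC(=O)c2c(O)cc(OC(C)(C)C#C)cc2O1 | intermediate
5 | 5-hydroxy-2,2-dimethyl-4H-1,3-benzodioxin-4-one with a 2,2-dimethyl-2H-pyran fused at C7 (O) and C8 (CH=CH) | CC1(C)OC(=O)c2c(O)cc3OC(C)(C)C=Cc3c2O1 | intermediate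
6 | 5-(allyloxy) ether of 5 | C=CCOc1cc2OC(C)(C)C=Cc2c2OC(C)(C)OC(=O)c12 | intermediate
7 | 1-(2,4,5-trihydroxyphenyl)ethanone | CC(=O)c1cc(O)c(O)cc1O | starting material
8 | 1-[2-hydroxy-4,5-bis(triisopropylsilyloxy)phenyl]ethanone | CC(=O)c1cc(O[Si](C(C)C)(C(C)C)C(C)C)c(O[Si](C(C)C)(C(C)C)C(C)C)cc1O | intermediate
9 | 2-(propan-2-ylidene)-7,8-bis(triisopropylsilyloxy)-3,4-dihydro-1-benzoxepin-5(2H)-one | CC(C)=C1CCC(=O)c2cc(O[Si](C(C)C)(C(C)C)C(C)C)c(O[Si](C(C)C)(C(C)C)C(C)C)cc2O1 | intermediate
10 | 4-[7-(allyloxy)-5-hydroxy-2,2-dimethyl-2H-chromene-6-carbonyl] derivative of 9 (1,3-diketone, racemic at C4 of the benzoxepinone) | CC(C)=C1CC(C(=O)c3c(O)c4C=CC(C)(C)Oc4cc3OCC=C)C(=O)c2cc(O[Si](C(C)C)(C(C)C)C(C)C)c(O[Si](C(C)C)(C(C)C)C(C)C)cc2O1 | intermediate (not isolated)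
11 | 5-O-allyl, 6-unsubstituted, 4′,5′-bis(triisopropylsilyl) analogue of the target | C=CCOc1cc2OC(C)(C)C=Cc2c2oc3c(CC(=C(C)C)Oc4cc(O[Si](C(C)C)(C(C)C)C(C)C)c(O[Si](C(C)C)(C(C)C)C(C)C)cc4-3)c(=O)c12 | intermediate
12 | 6-allyl-5-hydroxy, 4′,5′-bis(triisopropylsilyl) analogue of the target | C=CCc1c(O)c2c(=O)c3CC(=C(C)C)Oc4cc(O[Si](C(C)C)(C(C)C)C(C)C)c(O[Si](C(C)C)(C(C)C)C(C)C)cc4-c3oc2c2C=CC(C)(C)Oc12 | intermediate
13 | 4′,5′-bis(triisopropylsilyl) ether of isocycloheterophyllin | CC(C)=CCc1c(O)c2c(=O)c3CC(=C(C)C)Oc4cc(O[Si](C(C)C)(C(C)C)C(C)C)c(O[Si](C(C)C)(C(C)C)C(C)C)cc4-c3oc2c2C=CC(C)(C)Oc12 | intermediate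
14 | isocycloheterophyllin | CC(C)=CCc1c2c(c3oc4c(c(=O)c3c1O)CC(=C(C)C)Oc1cc(O)c(O)cc1-4)C=CC(C)(C)O2 | target

## Step count and risk

Total step count: 10. Longest linear sequence: 8 steps (1, 2, 3, 4, 7, 8, 9, 10).

**Step 6 (key step, proposed new method).** The most likely failure is slow enolisation and C-alkylation by the non-stabilised methyl ketone in a seven-membered closure. The aryloxy-allyl palladium intermediate would then be drained by β-hydride elimination to a diene or by irreversible capture by methoxide, and the catalyst would stall. Fallback with known chemistry, from 8 back to 9: double deprotonation of 8 with LiN(iPr)2 and C-alkylation of the dianion at the allylic bromide of 1,2-dibromo-3-methylbut-2-ene should give 4-bromo-1-[2-hydroxy-4,5-bis(triisopropylsilyloxy)phenyl]-5-methylhex-4-en-1-one F1. Copper-catalysed intramolecular O-vinylation of its phenol (CuI, 1,10-phenanthroline, Cs2CO3, toluene, 110 °C) then closes the oxepine and returns to 9.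

**Step 7.** The lactone carbonyl of 6 is flanked by two oxygen substituents and is electron-rich, so attack by the hindered enolate may be slow, O-acylation may compete, and retro-Claisen cleavage may accompany the basic dehydration. Fallback, from 6 and 9 back to 10: reduction of 6 with iBu2AlH at −78 °C (collapse of the lactol acetal with loss of acetone) should give 7-(allyloxy)-5-hydroxy-2,2-dimethyl-2H-chromene-6-carbaldehyde F2. Aldol addition of the lithium enolate of 9 to F2 (one extra equivalent of LiN(SiMe3)2 for the phenol) should give the β-hydroxy ketone F3 as a diastereomer mixture. Oxidation of its benzylic alcohol with MnO2 leads to 10, which is cyclodehydrated with DBU as in step 7.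

**Step 3.** The sigmatropic shift may go to C6 instead of C8, because C6 also lies between two oxygens; this would give the linear pyran and in the end the wrong flavone isomer. Fallback, from 4 back to 6, with the regiochemistry enforced by symmetry:
- Opening the acetonide of 4 with NaOMe/MeOH should give the symmetric methyl 2,6-dihydroxy-4-[(2-methylbut-3-yn-2-yl)oxy]benzoate F4.
- Heating F4 can only give methyl 5,7-dihydroxy-2,2-dimethyl-2H-chromene-6-carboxylate F5, since both ortho positions are equivalent.
- Mono-allylation at the less hindered phenol (K2CO3, allyl bromide; the phenol peri to the pyran CH stays chelated) should give methyl 7-(allyloxy)-5-hydroxy-2,2-dimethyl-2H-chromene-6-carboxylate F6.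
- Saponification (KOH, aqueous EtOH, reflux) gives 7-(allyloxy)-5-hydroxy-2,2-dimethyl-2H-chromene-6-carboxylic acid F7.
- Acetonide formation (acetone, trifluoroacetic anhydride, trifluoroacetic acid) returns to 6.

**Step 8.** At 190 °C the exocyclic enol ether double bond may migrate or silyl groups may be lost on the advanced intermediate, and conversion may stay incomplete. Fallback, from 6 (with 9) back to 14, moving rearrangement and metathesis to the small fragment:
- Heating 6 should give the 6-allyl-5-hydroxy pyrano-benzodioxinone F8.
- Cross-metathesis with 2-methylbut-2-ene gives the 6-prenyl compound F9.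
- Silylation (iPr3SiOSO2CF3, 2,6-lutidine) gives the 5-O-triisopropylsilyl ether F10.
- Union with 9 under the conditions of step 7 should give the 5,4′,5′-tris(triisopropylsilyl) ether of the target F11.
- Buffered Bu4NF then gives 14.

## Further compounds

F1 | step 6 | 4-bromo-1-[2-hydroxy-4,5-bis(triisopropylsilyloxy)phenyl]-5-methylhex-4-en-1-one | CC(C)=C(Br)CCC(=O)c1cc(O[Si](C(C)C)(C(C)C)C(C)C)c(O[Si](C(C)C)(C(C)C)C(C)C)cc1O
F2 | step 7 | 7-(allyloxy)-5-hydroxy-2,2-dimethyl-2H-chromene-6-carbaldehyde | C=CCOc1cc2OC(C)(C)C=Cc2c(O)c1C=O
F3 | step 7 | 4-{[7-(allyloxy)-5-hydroxy-2,2-dimethyl-2H-chromen-6-yl](hydroxy)methyl} derivative of 9 (diastereomer mixture) | CC(C)=C1CC(C(O)c3c(O)c4C=CC(C)(C)Oc4cc3OCC=C)C(=O)c2cc(O[Si](C(C)C)(C(C)C)C(C)C)c(O[Si](C(C)C)(C(C)C)C(C)C)cc2O1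
F4 | step 3 | methyl 2,6-dihydroxy-4-[(2-methylbut-3-yn-2-yl)oxy]benzoate | COC(=O)c1c(O)cc(OC(C)(C)C#C)cc1O
F5 | step 3 | methyl 5,7-dihydroxy-2,2-dimethyl-2H-chromene-6-carboxylate | COC(=O)c1c(O)cc2OC(C)(C)C=Cc2c1O
F6 | step 3 | methyl 7-(allyloxy)-5-hydroxy-2,2-dimethyl-2H-chromene-6-carboxylate | COC(=O)c1c(OCC=C)cc2OC(C)(C)C=Cc2c1O
F7 | step 3 | 7-(allyloxy)-5-hydroxy-2,2-dimethyl-2H-chromene-6-carboxylic acid | OC(=O)c1c(OCC=C)cc2OC(C)(C)C=Cc2c1O
F8 | step 8 | 6-allyl-5-hydroxy pyrano-benzodioxinone (6-allyl derivative of 5) | C=CCc1c(O)c2C(=O)OC(C)(C)Oc2c2C=CC(C)(C)Oc12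
F9 | step 8 | 6-(3-methylbut-2-en-1-yl)-5-hydroxy pyrano-benzodioxinone | CC(C)=CCc1c(O)c2C(=O)OC(C)(C)Oc2c2C=CC(C)(C)Oc12
F10 | step 8 | 5-O-triisopropylsilyl ether of F9 | CC(C)=CCc1c(O[Si](C(C)C)(C(C)C)C(C)C)c2C(=O)OC(C)(C)Oc2c2C=CC(C)(C)Oc12
F11 | step 8 | 5,4′,5′-tris(triisopropylsilyl) ether of isocycloheterophyllin | CC(C)=CCc1c2c(c3oc4c(c(=O)c3c1O[Si](C(C)C)(C(C)C)C(C)C)CC(=C(C)C)Oc1cc(O[Si](C(C)C)(C(C)C)C(C)C)c(O[Si](C(C)C)(C(C)C)C(C)C)cc1-4)C=CC(C)(C)O2
A1 | alternative 1 | 3-(2-bromo-3-methylbut-2-en-1-yl)-2′-hydroxy flavone with rings A and E complete and 4′,5′-bis(triisopropylsilyl) ethers | CC(C)=CCc1c(O)c2c(=O)c(CC(Br)=C(C)C)c(-c3cc(O[Si](C(C)C)(C(C)C)C(C)C)c(O[Si](C(C)C)(C(C)C)C(C)C)cc3O)oc2c2C=CC(C)(C)Oc12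
A2 | alternative 2 | seven-membered aryl lactone (C3–CH2–C(=O)–O–C2′) of the bis-silylated flavone | CC(C)=CCc1c(O)c2c(=O)c3CC(=O)Oc4cc(O[Si](C(C)C)(C(C)C)C(C)C)c(O[Si](C(C)C)(C(C)C)C(C)C)cc4-c3oc2c2C=CC(C)(C)Oc12
A3 | alternative 3 | 3-prenyl-2′-hydroxy flavone with rings A and E complete and 4′,5′-bis(triisopropylsilyl) ethers | CC(C)=CCc1c(O)c2c(=O)c(CC=C(C)C)c(-c3cc(O[Si](C(C)C)(C(C)C)C(C)C)c(O[Si](C(C)C)(C(C)C)C(C)C)cc3O)oc2c2C=CC(C)(C)Oc12
A4 | alternative 3 | oxepine with isopropenyl group on the O-bearing sp3 carbon (racemic) | CC(C)=CCc1c(O)c2c(=O)c3CC(C(C)=C)Oc4cc(O[Si](C(C)C)(C(C)C)C(C)C)c(O[Si](C(C)C)(C(C)C)C(C)C)cc4-c3oc2c2C=CC(C)(C)Oc12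
A5 | alternative 3 | six-membered pyran isomer, C3–CH(CH=CMe2)–O–C2′ (racemic) | CC(C)=CCc1c(O)c2c(=O)c3C(C=C(C)C)Oc4cc(O[Si](C(C)C)(C(C)C)C(C)C)c(O[Si](C(C)C)(C(C)C)C(C)C)cc4-c3oc2c2C=CC(C)(C)Oc12
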